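## Structural features

The target is an unsymmetrical methylene-bridged pair of acylphloroglucinol units. One half is a 2,2-dimethyl-2H-chromene with a fully substituted benzene ring (C5–OH, C6–CH2 bridge, C7–OH, C8–butanoyl), and its pyran oxygen O1 is ortho to the acyl-bearing carbon C8. The other half, ring B, is an enolised cyclohexane-1,3,5-trione, numbered here B1 (bridge), B2 (C–OH), B3 (quaternary: methyl and (E)-geranyl), B4 (C–OH), B5 (acetyl) and B6 (C=O). B3 is the only stereocentre, (R) in the tautomer written; it has no stereogenic neighbour, lies between B2 and B4, and is stereogenic only because B1 and B5 carry different groups. It cannot epimerise by enolisation, but loss of the bridge from a ring B that has no acetyl group yet gives an achiral trione, so that stage is configurationally exposed. The fragile groups are the bridge (retro-Michael cleavage and scrambling in warm base), the chromene and geranyl alkenes (acid-induced cyclisation onto neighbouring OH groups) and the β-triketone (retro-Claisen cleavage). The real difficulty is absolute control at B3 inside a flat, pseudo-symmetric, tautomerising ring, together with a cross-selective bridge and the less favoured chromene orientation. The key step exploits two hidden skeletons: B2–B3–B4–B5 is an α,α-disubstituted acetoacetic ester (ester carbon B2, ketone carbon B4, methyl carbon B5), and B6–B1–CH2–C6–C5–O is a 3,4-dihydrocoumarin, so ring B can be closed from these two pieces by making only B5–B6 and B1–B2.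

## Logic of the disconnections

**19 to 17.** The bond cut is B5–C(acetyl).
- Reason: the acetyl methyl group would compete with B1 as the carbon nucleophile in the ring closure below. B5 is also the only C–H carbon left in ring B of 17, so putting the acetyl back needs no regiocontrol.
- Gain: small (two carbons), but it removes the one ambiguity of the key step.
- Demand: C-acylation must beat acylation of two phenols. The base must be mild enough not to cleave the bridge, because 17 is the configurationally exposed stage.

**17 to 15 + 9 (through 16), the key disconnection.** The bonds cut are the ring bonds B1–B2 and B5–B6. In the backward sense the freed B6 carbonyl is tied to the C5 oxygen of the chromene as a lactone, a ring that 19 does not contain.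
- In one sentence: ring B is not derived from an arene but is closed by a double Claisen condensation between the methyl-ketone enolate of 15 and the lactone 9. That sentence does not describe the usual plan, which dearomatises an arene at B3 and then builds the bridge with a one-carbon electrophile.
- Reason: the stereocentre is moved out of the flat ring into an open chain, where its two carbonyl neighbours are chemically different. The bridge carbon is carried in rather than made in a cross-coupling.
- Gain: two fragments of similar size (17 and 18 carbons), one holding only the stereocentre and the other only the aromatic regiochemistry.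
- Demand: the ketone carbon of 15 must become B4 and its ester carbon B2, since the opposite pairing would give the enantiomer. The second bond must form by C-acylation, not O-acylation, and without nucleophilic alkoxide at high temperature.

**15 to 12 + 13 (through 14), then 12 to 10 + 11.** The bonds cut are B3–CH2(geranyl) and then the enamine C–N bond.
- Reason: B3 is the α-carbon of a β-keto ester, for which auxiliary-controlled alkylation to a quaternary centre is an established reaction type. The ethyl ester needed later as electrophile is tolerated.
- Gain: three commercial compounds.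
- Demand: one face of a tetrasubstituted aza-enolate must be alkylated, by SN2 attack at the primary carbon of 13, so that the E-alkene is kept.

**9 to 6 + 7 (through 8).** The bonds cut are C4–C4a and O1–C2 of the pyran ring.
- Reason: in 6 the only free ring carbon is flanked by one free OH, which is ortho to the acyl carbon, and by the lactone oxygen. The pyran can therefore close in one direction only.
- Gain: the chromene orientation is fixed by a ring that the key step needs anyway.
- Demand: the lactone must survive the chromenylation and must not migrate to the other ortho oxygen.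

**6 to 2 + 3 + a one-carbon electrophile (through 4 and 5).** The bonds cut are C6–CH2, CH2–B1 and O–B6.
- Reason: one operation installs the bridge carbon, B1 and B6.
- Gain: a symmetric, simple arene.
- Demand: the lactone must close onto the oxygen para to the ketone, and self-bridging of 2 must be outrun.

**2 to 1.** The bond cut is aryl–C(=O) of the butanoyl group. The acylation of a C3-symmetric arene has no regiochemical issue; the only demand is to stop at mono-acylation.

## Other disconnections considered

**Alternative 1:** (the first that comes to mind) Cut one C–C bond of the bridge. The forward key step condenses the complete ring-B monomer A1 with the chromene A2 through a one-carbon electrophile. A1 would come from catalytic asymmetric dearomative geranylation of the methylated acylphloroglucinol A3. Four grounds speak against it: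
- A1 and A2 are both carbon nucleophiles toward the same electrophile and bridging is reversible, so two homodimers compete with the cross product on statistical grounds.
- In A3 the unsubstituted ring carbon and three oxygens compete with the methyl-bearing carbon, and attack at the unsubstituted carbon is favoured because it rearomatises.
- The new stereocentre would lie on a flat nucleophile outside the allyl fragment held by the catalyst. The reacting allyl terminus is a plain CH2, which gives facial discrimination little to grip.
- A2 needs pyran closure onto a chelated ortho oxygen of 2, against its natural bias.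

The chosen plan answers all four points by construction and is no longer.

**Alternative 2:** Cut the bridge–B1 bond, but from an achiral partner. The forward key step is a catalytic enantioselective conjugate addition of the achiral trione A4 to the ortho-quinone methide released from the Mannich base A5. It would give 17 by desymmetrisation, so bridge and stereocentre would be set together. The idea uses the same hidden symmetry as the chosen plan, but three grounds speak against it:
- The two enantiotopic carbons of A4 differ only through methyl versus geranyl two bonds away, and attack from either face of a given carbon gives the same product. The catalyst would have to tell left from right on a nearly symmetric disc.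
- The addition is reversible and its reverse regenerates achiral A4, so selectivity can leak away.
- A4 has no clean preparation from an arene, and A5 inherits the orientation problem of A2.

The step count is not lower, because the acetyl group must still follow.

**Alternative 3:** Cut B3–CH2(geranyl) in the complete carbon skeleton. The forward key step is a late palladium-catalysed asymmetric dearomative allylic alkylation of the fully aromatic dimer A6 with a geranyl electrophile, giving 19 in the last step. This would be a union at the fully substituted carbon. Grounds against it: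
- A6 offers five acidic OH groups and several fully substituted nucleophilic ring carbons, including the two that carry the bridge, so site selectivity rests on small differences.
- Linear versus branched attack and the facial problem of Alternative 1 remain.
- A6 itself must be made by the statistical bridging of Alternative 1.

All the risk would sit in the last step, on the most valuable material.

Key step: step 6

Assumption: the sense of induction in step 5 is taken from the chelate model given there; if it proves opposite, D-valine tert-butyl ester replaces 11 and nothing else changes. CIP descriptors of ring-B compounds refer to the tautomer written in the SMILES.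

## Steps

Step 1
Reactants: 1 phloroglucinol (benzene-1,3,5-triol)
Product: 2 1-(2,4,6-trihydroxyphenyl)butan-1-one
Conditions: butanoyl chloride (1.0 equiv), AlCl3 (3 equiv), CH2Cl2/MeNO2, 0 to 40 °C; aq. HCl
Reagents that add atoms: butanoyl chloride, CCCC(=O)Cl
Why: Friedel–Crafts acylation of a very electron-rich arene; the aryl ketone formed is deactivated and held as an aluminium chelate, so one equivalent of acid chloride should stop at mono-acylation.

Step 2
Reactants: 2 1-(2,4,6-trihydroxyphenyl)butan-1-one; 3 Meldrum's acid (2,2-dimethyl-1,3-dioxane-4,6-dione)
Product: 6 6-butanoyl-5,7-dihydroxy-3,4-dihydro-2H-chromen-2-one, via 5-methylene Meldrum's acid 4 (not isolated), via benzylated Meldrum's acid 5 (not isolated)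
Conditions: (CH2O)n (1.0 equiv), L-proline (10 mol %), MeCN, 25 °C; then pyridine, 100 °C
Reagents that add atoms: formaldehyde (as paraformaldehyde), C=O
Why: Knoevenagel condensation of 3 with formaldehyde gives the strong acceptor 4, to which ring carbon C3 of 2 adds (Michael addition of an acylphloroglucinol carbon to an alkylidene 1,3-dicarbonyl compound) to give 5; on heating a neighbouring phenol opens the dioxanedione and acetone and CO2 are lost, the known phenol/aldehyde/Meldrum's acid entry to 3,4-dihydrocoumarins. The OH para to the ketone is the most acidic and is not tied up in the hydrogen bond to the ketone, so it should lactonise first, and the O-acylated ring is then too poor a nucleophile for a second annulation.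

Step 3
Reactants: 6 6-butanoyl-5,7-dihydroxy-3,4-dihydro-2H-chromen-2-one; 7 3-methylbut-2-enal
Product: 9 6-butanoyl-5-hydroxy-8,8-dimethyl-3,4-dihydro-2H,8H-pyrano[2,3-f]chromen-2-one, via ortho-quinone methide 8 (not isolated)
Conditions: 7 (2 equiv), pyridine, 115 °C
Reagents that add atoms: none
Why: Base-mediated chromenylation: aldol-type attack of the only free ring carbon on 7, loss of water to 8 and oxa-6π electrocyclisation. Of the two oxygens that flank this carbon one is locked in the lactone, so the pyran can close only onto the oxygen ortho to the butanoyl group, which is the orientation of 19.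

Step 4
Reactants: 10 ethyl 2-methyl-3-oxobutanoate (racemic); 11 L-valine tert-butyl ester (free base)
Product: 12 ethyl (Z)-3-{[(2S)-1-tert-butoxy-3-methyl-1-oxobutan-2-yl]amino}-2-methylbut-2-enoate
Conditions: BF3·OEt2 (cat.), toluene, Dean–Stark reflux
Reagents that add atoms: none
Why: Acid-catalysed condensation of a β-keto ester with a primary amine under removal of water; the (Z)-enamino ester is favoured by the N–H···O=C hydrogen bond, and the stereocentre of 10 disappears in it.

Step 5
Reactants: 12 ethyl (Z)-3-{[(2S)-1-tert-butoxy-3-methyl-1-oxobutan-2-yl]amino}-2-methylbut-2-enoate; 13 geranyl bromide ((2E)-1-bromo-3,7-dimethylocta-2,6-diene)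
Product: 15 ethyl (2S,4E)-2-acetyl-2,5,9-trimethyldeca-4,8-dienoate, via alkylated ketimine 14 (not isolated)
Conditions: LDA (1.1 equiv), toluene, −78 °C; HMPA (2 equiv); 13, −78 to −55 °C; then aq. citric acid, 25 °C
Reagents that add atoms: water, O
Why: Diastereoselective alkylation of a lithiated chiral enamino ester derived from a valine ester: nitrogen, the ethyl-ester carbonyl and the valine-ester carbonyl bind lithium in one plane and the isopropyl group stands on one face. HMPA takes the free lithium site on the opposite face and screens it, so the carbon nucleophile should meet the primary carbon of 13 (SN2, E-alkene untouched) from the isopropyl-side face, where that group is remote from the reacting carbon; this sets B3 as (S) in 15. Mild aqueous acid hydrolyses 14 and returns the auxiliary.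

Step 6
Reactants: 15 ethyl (2S,4E)-2-acetyl-2,5,9-trimethyldeca-4,8-dienoate; 9 6-butanoyl-5-hydroxy-8,8-dimethyl-3,4-dihydro-2H,8H-pyrano[2,3-f]chromen-2-one
Product: 17 (4S)-2-[(8-butanoyl-5,7-dihydroxy-2,2-dimethyl-2H-chromen-6-yl)methyl]-4-[(2E)-3,7-dimethylocta-2,6-dienyl]-3,5-dihydroxy-4-methylcyclohexa-2,5-dien-1-one, via open-chain diketo ester 16 (not isolated)
Conditions: 15, LiHMDS (2.2 equiv), THF, −78 °C; add 9 (as Li phenoxide, LiHMDS 1.0 equiv), −78 to −40 °C; then LDA (3 equiv), DMPU, −78 to 0 °C; 1 M HCl, 0 °C
Reagents that add atoms: none
Why: LiHMDS can enolise 15 only at the acetyl methyl group because B3 is quaternary, and this enolate (B5) attacks the aryl-ester carbonyl of 9 (B6), which is far more electrophilic and less hindered than the neopentyl-type ethyl ester of 15 or the chelated, di-ortho-substituted aryl ketone. Collapse of the adduct (or the equivalent elimination–addition path through a ketene) expels the C5 phenoxide, opens the temporary lactone and gives the diketonate of 16, a crossed Claisen acylation of a ketone enolate by a phenolic lactone. LDA then removes a proton from B1, the only γ-position of the diketonate that bears hydrogen, and this most basic carbon of the polyanion attacks the ethyl ester B2 in an intramolecular Claisen (Dieckmann-type) condensation, the reaction type by which gem-dialkyl cyclohexane-1,3,5-triones are closed from open-chain keto esters. Ring B closes in the 6-(enolendo)-exo-trig mode, helped by the Thorpe–Ingold effect of B3 and made irreversible by deprotonation of the vinylogous acid that forms. No stereocentre is created: B3 has no α-hydrogen and none of its four bonds is touched, so it is carried through unchanged. What must be secured is the pairing ketone carbon to B4 and ester carbon to B2, since the opposite pairing gives the enantiomer, and this is fixed because one carbonyl of 15 anchors the nucleophile while the other can act only as electrophile. O-Acylation by the enolate oxygen on B6 is the main competitor but is reversed by the liberated ethoxide, whereas C-acylation is not; DMPU loosens the lithium chelate of the diketonate so that it can adopt the open geometry in which B1 and B2 come within bonding distance. The medium holds no nucleophilic alkoxide until the closing event and stays at or below 0 °C, which guards against retro-Claisen and retro-Michael cleavage.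

Step 7
Reactants: 17 (4S)-2-[(8-butanoyl-5,7-dihydroxy-2,2-dimethyl-2H-chromen-6-yl)methyl]-4-[(2E)-3,7-dimethylocta-2,6-dienyl]-3,5-dihydroxy-4-methylcyclohexa-2,5-dien-1-one
Product: 19 (4R)-2-acetyl-6-[(8-butanoyl-5,7-dihydroxy-2,2-dimethyl-2H-chromen-6-yl)methyl]-4-[(2E)-3,7-dimethylocta-2,6-dienyl]-3,5-dihydroxy-4-methylcyclohexa-2,5-dien-1-one (target), via ring-B enol acetate 18 (not isolated)
Conditions: Ac2O (1.05 equiv), Et3N (1.2 equiv), DMAP (0.3 equiv), CH2Cl2, 0 to 25 °C; pH 4 buffer
Reagents that add atoms: acetic anhydride, CC(=O)OC(C)=O
Why: The vinylogous acid of ring B is far more acidic than the chelated phenols, so its enolate should be acetylated first to 18, and DMAP then shuttles the acetyl group from oxygen to B5 (O-to-C acyl migration of enol esters of cyclic 1,3-diones, the standard entry to 2-acyl-1,3-diones). B5 is the only ring-B carbon whose acylation ends in an enolisable, hydrogen-bonded triketone, so it is the thermodynamic sink; B3 is untouched and its descriptor changes from (S) to (R) only because the priorities of B2 and B4 swap.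

## Compound list

1 | phloroglucinol | Oc1cc(O)cc(O)c1 | starting material
2 | 1-(2,4,6-trihydroxyphenyl)butan-1-one | CCCC(=O)c1c(O)cc(O)cc1O | intermediate
3 | Meldrum's acid | CC1(C)OC(=O)CC(=O)O1 | starting material
4 | 2,2-dimethyl-5-methylidene-1,3-dioxane-4,6-dione | C=C1C(=O)OC(C)(C)OC1=O | intermediate (not isolated)
5 | 5-[(3-butanoyl-2,4,6-trihydroxyphenyl)methyl]-2,2-dimethyl-1,3-dioxane-4,6-dione | CCCC(=O)c1c(O)cc(O)c(CC2C(=O)OC(C)(C)OC2=O)c1O | intermediate (not isolated)
6 | 6-butanoyl-5,7-dihydroxy-3,4-dihydro-2H-chromen-2-one | CCCC(=O)c1c(O)cc2OC(=O)CCc2c1O | intermediate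
7 | 3-methylbut-2-enal | CC(C)=CC=O | starting material
8 | 6-butanoyl-5-hydroxy-8-(3-methylbut-2-enylidene)-3,4-dihydro-2H-chromene-2,7(8H)-dione | CCCC(=O)C1=C(O)C2=C(OC(=O)CC2)C(=CC=C(C)C)C1=O | intermediate (not isolated)
9 | 6-butanoyl-5-hydroxy-8,8-dimethyl-3,4-dihydro-2H,8H-pyrano[2,3-f]chromen-2-one | CCCC(=O)c1c(O)c2CCC(=O)Oc2c2C=CC(C)(C)Oc12 | intermediate
10 | ethyl 2-methyl-3-oxobutanoate (racemic) | CCOC(=O)C(C)C(C)=O | starting material
11 | L-valine tert-butyl ester | CC(C)[C@H](N)C(=O)OC(C)(C)C | starting material
12 | ethyl (Z)-3-{[(2S)-1-tert-butoxy-3-methyl-1-oxobutan-2-yl]amino}-2-methylbut-2-enoate | CCOC(=O)/C(C)=C(C)\N[C@@H](C(C)C)C(=O)OC(C)(C)C | intermediate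
13 | geranyl bromide | CC(C)=CCC/C(C)=C/CBr | starting material
14 | ethyl (2S,4E)-2-{1-[(2S)-1-tert-butoxy-3-methyl-1-oxobutan-2-yl]iminoethyl}-2,5,9-trimethyldeca-4,8-dienoate | CCOC(=O)[C@@](C)(C/C=C(\C)CCC=C(C)C)C(C)=N[C@@H](C(C)C)C(=O)OC(C)(C)C | intermediate (not isolated)
15 | ethyl (2S,4E)-2-acetyl-2,5,9-trimethyldeca-4,8-dienoate | CCOC(=O)[C@@](C)(C/C=C(\C)CCC=C(C)C)C(C)=O | intermediate
16 | ethyl (2S)-7-(8-butanoyl-5,7-dihydroxy-2,2-dimethyl-2H-chromen-6-yl)-2-[(2E)-3,7-dimethylocta-2,6-dienyl]-2-methyl-3,5-dioxoheptanoate | CCOC(=O)[C@@](C)(C/C=C(\C)CCC=C(C)C)C(=O)CC(=O)CCc1c(O)c(C(=O)CCC)c2OC(C)(C)C=Cc2c1O | intermediate (not isolated)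
17 | (4S)-2-[(8-butanoyl-5,7-dihydroxy-2,2-dimethyl-2H-chromen-6-yl)methyl]-4-[(2E)-3,7-dimethylocta-2,6-dienyl]-3,5-dihydroxy-4-methylcyclohexa-2,5-dien-1-one | CCCC(=O)c1c(O)c(CC2=C(O)[C@@](C)(C/C=C(\C)CCC=C(C)C)C(O)=CC2=O)c(O)c2c1OC(C)(C)C=C2 | intermediate
18 | enol acetate of 17 at the B4 oxygen, (R) as written, B3 unchanged in space | CCCC(=O)c1c(O)c(CC2=C(O)[C@@](C)(C/C=C(\C)CCC=C(C)C)C(OC(C)=O)=CC2=O)c(O)c2c1OC(C)(C)C=C2 | intermediate (not isolated)
19 | (4R)-2-acetyl-6-[(8-butanoyl-5,7-dihydroxy-2,2-dimethyl-2H-chromen-6-yl)methyl]-4-[(2E)-3,7-dimethylocta-2,6-dienyl]-3,5-dihydroxy-4-methylcyclohexa-2,5-dien-1-one | CCCC(=O)c1c(O)c(CC2=C(O)[C@@](C)(C/C=C(\C)CCC=C(C)C)C(O)=C(C(C)=O)C2=O)c(O)c2c1OC(C)(C)C=C2 | target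

## Step count and least certain steps

Total step count: 7. Longest linear sequence: 5 steps (1, 2, 3, 6, 7). The second branch (4, 5) joins at step 6.

**Step 6 (key step).** The most likely failure is that the first C–C bond forms but the ring closure lags.
- The lithium diketonate prefers a chelated shape that holds B1 and B2 apart.
- The polyanion (two phenoxides, diketonate, B1 carbanion) may aggregate or precipitate.
- Proton transfer from the α-positions of the lactone or the butanoyl group may consume enolate.
- Forcing the closure by long warming would open alkoxide-induced retro-Claisen cleavage at B4 and retro-Michael cleavage of the bridge. Both pass through achiral stages and would erode the enantiomeric purity.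

Fallback (sets out from 9 and 13, returns at 17): the order of the two C–C bonds is reversed, so that the ring is closed by a doubly activated carbon.
- Lactone 9 is opened with the lithium enolate of 2-(trimethylsilyl)ethyl acetate to the β-keto ester F1.
- In parallel 13 alkylates the sodium salt of diethyl methylmalonate to the achiral diester F2.
- Mono-saponification, then crystallisation of the salt with one enantiomer of 1-phenylethylamine, gives the (R)-half-ester F3, which oxalyl chloride converts into the acid chloride F4.
- The polyanion of F1 (LDA, γ-carbanion of the β-keto ester at B1) is acylated by F4 to the open-chain triketo diester F5.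
- B5, now flanked by two carbonyl groups, closes onto the ethyl ester B4 with DBU (Claisen cyclisation of a triketo ester) to the ring-B carboxylate F6.
- Fluoride removes the silylethyl group and decarboxylation follows in the same flask to give 17.

**Step 2.** Three things may go wrong:
- The lactone may close onto an ortho oxygen, or migrate between the two oxygens in hot pyridine, which would lift the regiocontrol of step 3.
- Formaldehyde may bridge two molecules of 2 before it is taken up by 3.
- A second annulation may occur at the remaining ring carbon.

Fallback (sets out from 2, returns at 9): the para oxygen is blocked by a protecting group instead of the lactone.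
- Selective silylation of the non-chelated OH (TIPSCl, imidazole) gives the silyl ether F7.
- Chromenylation with 7 in pyridine can then close only onto an ortho oxygen and gives the silylated chromene F8.
- Fluoride frees the dihydroxychromene F9.
- The annulation with 3 and formaldehyde at its single free carbon gives 9, the isomeric lactone F10, or both. The direction of this closure no longer matters, because either lactone is opened in step 6 to the same 16.

**Step 5.** Facial selectivity may be eroded with a large, flexible allylic halide, N-alkylation or SN2′ attack may compete, and the sense of induction rests on a model.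

Fallback (sets out from 13, returns at 15): the stereocentre is obtained by resolution of a malonate rather than by auxiliary control. The diester F2 is mono-saponified, and the (S)-half-ester F11 is crystallised with the other enantiomer of the resolving amine. The unwanted half-ester can be re-esterified to achiral F2 and recycled. Oxalyl chloride gives the acid chloride F12, and lithium dimethylcuprate converts it into the methyl ketone 15 without touching the ester.

**Step 7.** Acetyl transfer to the phenolic oxygens may compete with transfer to B5. Prolonged contact with amine base may start retro-Michael cleavage of the bridge at the one stage where this costs configuration.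

Fallback (sets out from 17, returns at 19): chemoselectivity is given up in favour of exhaustive acylation and later release. Excess acetic anhydride in pyridine gives the triacetate F13. Catalytic cyanide with triethylamine moves only the enol acetate from oxygen to B5, giving the C-acetyl bis(aryl acetate) F14. Brief methanolysis (K2CO3, MeOH, 0 °C) then frees the two phenols to give 19.

## Further compounds

F1 | step 6 | 2-(trimethylsilyl)ethyl 5-(8-butanoyl-5,7-dihydroxy-2,2-dimethyl-2H-chromen-6-yl)-3-oxopentanoate | C[Si](C)(C)CCOC(=O)CC(=O)CCc1c(O)c(C(=O)CCC)c2OC(C)(C)C=Cc2c1O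
F2 | step 6 | diethyl 2-[(2E)-3,7-dimethylocta-2,6-dienyl]-2-methylmalonate | CCOC(=O)C(C)(C/C=C(\C)CCC=C(C)C)C(=O)OCC
F3 | step 6 | (2R,4E)-2-(ethoxycarbonyl)-2,5,9-trimethyldeca-4,8-dienoic acid | OC(=O)[C@@](C)(C/C=C(\C)CCC=C(C)C)C(=O)OCC
F4 | step 6 | ethyl (2S,4E)-2-(chlorocarbonyl)-2,5,9-trimethyldeca-4,8-dienoate | ClC(=O)[C@@](C)(C/C=C(\C)CCC=C(C)C)C(=O)OCC
F5 | step 6 | 1-ethyl 7-[2-(trimethylsilyl)ethyl] (2R)-4-[(8-butanoyl-5,7-dihydroxy-2,2-dimethyl-2H-chromen-6-yl)methyl]-2-[(2E)-3,7-dimethylocta-2,6-dienyl]-2-methyl-3,5-dioxoheptanedioate (C4 epimerisable) | C[Si](C)(C)CCOC(=O)CC(=O)C(Cc1c(O)c(C(=O)CCC)c2OC(C)(C)C=Cc2c1O)C(=O)[C@@](C)(C/C=C(\C)CCC=C(C)C)C(=O)OCC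
F6 | step 6 | 2-(trimethylsilyl)ethyl ester of the B5-carboxylic acid of 17, (R) as written | CCCC(=O)c1c(O)c(CC2=C(O)[C@@](C)(C/C=C(\C)CCC=C(C)C)C(O)=C(C(=O)OCC[Si](C)(C)C)C2=O)c(O)c2c1OC(C)(C)C=C2
F7 | step 2 | 1-[2,6-dihydroxy-4-(triisopropylsilyloxy)phenyl]butan-1-one | CCCC(=O)c1c(O)cc(O[Si](C(C)C)(C(C)C)C(C)C)cc1O
F8 | step 2 | 1-[7-hydroxy-2,2-dimethyl-5-(triisopropylsilyloxy)-2H-chromen-8-yl]butan-1-one | CCCC(=O)c1c(O)cc(O[Si](C(C)C)(C(C)C)C(C)C)c2C=CC(C)(C)Oc12
F9 | step 2 | 1-(5,7-dihydroxy-2,2-dimethyl-2H-chromen-8-yl)butan-1-one | CCCC(=O)c1c(O)cc(O)c2C=CC(C)(C)Oc12
F10 | step 2 | 10-butanoyl-5-hydroxy-8,8-dimethyl-3,4-dihydro-2H,8H-pyrano[3,2-g]chromen-2-one | CCCC(=O)c1c2OC(=O)CCc2c(O)c2C=CC(C)(C)Oc12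
F11 | step 5 | (2S,4E)-2-(ethoxycarbonyl)-2,5,9-trimethyldeca-4,8-dienoic acid | CCOC(=O)[C@@](C)(C/C=C(\C)CCC=C(C)C)C(=O)O
F12 | step 5 | ethyl (2R,4E)-2-(chlorocarbonyl)-2,5,9-trimethyldeca-4,8-dienoate | CCOC(=O)[C@@](C)(C/C=C(\C)CCC=C(C)C)C(=O)Cl
F13 | step 7 | triacetate of 17 (both phenols and the B4 enol), (R) as written | CCCC(=O)c1c(OC(C)=O)c(CC2=C(O)[C@@](C)(C/C=C(\C)CCC=C(C)C)C(OC(C)=O)=CC2=O)c(OC(C)=O)c2c1OC(C)(C)C=C2
F14 | step 7 | 5,7-di-O-acetate of 19, (R) | CCCC(=O)c1c(OC(C)=O)c(CC2=C(O)[C@@](C)(C/C=C(\C)CCC=C(C)C)C(O)=C(C(C)=O)C2=O)c(OC(C)=O)c2c1OC(C)(C)C=C2
A1 | alternative 1 | (4R)-2-acetyl-4-[(2E)-3,7-dimethylocta-2,6-dienyl]-3,5-dihydroxy-4-methylcyclohexa-2,5-dien-1-one | O=C1C=C(O)[C@@](C)(C/C=C(\C)CCC=C(C)C)C(O)=C1C(C)=O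
A2 | alternative 1 | 1-(5,7-dihydroxy-2,2-dimethyl-2H-chromen-8-yl)butan-1-one | CCCC(=O)c1c(O)cc(O)c2C=CC(C)(C)Oc12
A3 | alternative 1 | 1-(2,4,6-trihydroxy-3-methylphenyl)ethan-1-one | CC(=O)c1c(O)cc(O)c(C)c1O
A4 | alternative 2 | 2-[(2E)-3,7-dimethylocta-2,6-dienyl]-2-methylcyclohexane-1,3,5-trione | CC(C)=CCC/C(C)=C/CC1(C)C(=O)CC(=O)CC1=O
A5 | alternative 2 | 1-{6-[(dimethylamino)methyl]-5,7-dihydroxy-2,2-dimethyl-2H-chromen-8-yl}butan-1-one | CCCC(=O)c1c(O)c(CN(C)C)c(O)c2C=CC(C)(C)Oc12
A6 | alternative 3 | 1-{6-[(3-acetyl-2,4,6-trihydroxy-5-methylphenyl)methyl]-5,7-dihydroxy-2,2-dimethyl-2H-chromen-8-yl}butan-1-one | CCCC(=O)c1c(O)c(Cc2c(O)c(C)c(O)c(C(C)=O)c2O)c(O)c2C=CC(C)(C)Oc12
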